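The data were generated by integration on assumed constants, and the scatter is random.

The vessel is closed, stirred and isothermal, and whoever repeats this run should watch the incoming ligand more closely than the clock.

| setting | autumn | dawn | flask |
|---|---|---|---|
| starting complex | 0.050 M | 0.10 M | 0.050 M |
| incoming ligand | 0.060 M | 0.060 M | 0.0600 M |
| remark | the very flask that is asked about, followed so far | run made earlier |  |
| time |  |  | 5.0 h |

| run | time / h | complex with one exchanged / % |
|---|---|---|
| autumn | 0.333 | 15.7 |
| autumn | 0.667 | 24.4 |
| autumn | 1.50 | 34.5 |
| autumn | 4.00 | 47.1 |
| dawn | 0.417 | 17.4 |
| dawn | 1.33 | 26.6 |
| dawn | 2.50 | 31.4 |
| dawn | 4.00 | 32.6 |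

(readings scatter by 1 percentage point)

- for leaving ligand the idle adduct is counted in
- what is taken out of complex with one exchanged is counted as made
- the earlier runs were read with a standard deviation of 1 percentage point
- what may be going on: starting complex + incoming ligand <-> leaving ligand + complex with one exchanged; complex with one exchanged + incoming ligand <-> leaving ligand + complex with two exchanged; leaving ligand + incoming ligand <-> idle adduct; incoming ligand -> decomposed reagent; leaving ligand -> by-product carried off
- additions bring no volume worth counting

- red: change nothing and wait 5.0 h more
- green: at 5.0 h take out 90% of the complex with one exchanged then present, then wait 5.0 h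
- grey: at 5.0 h add incoming ligand, 50.0% of the amount charged, then wait 5.0 h
- blue: at 5.0 h add starting complex, 50.0% of the amount charged, then wait 5.0 h

- complex with one exchanged, in percent of the starting complex first charged, at 5.0 h
- which option adds most complex with one exchanged ("none" when 2 percentage points or less is all one gets) (red / green / grey / blue / none)
- complex with one exchanged present, with what was taken out counted in, in percent of the starting complex first charged, after grey
- complex with one exchanged present, with what was taken out counted in, in percent of the starting complex first charged, after blue

I build a ladder of times from the first reading of each run. My rung is the ligand clock, the time the charged ligand lasts if exchange keeps using it at its first pace: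

ligand clock = [incoming ligand] charged / first rate of making complex with one exchanged

dawn: 1.44 h

autumn: 2.55 h

The dawn clock is shorter than the autumn clock, and the autumn clock is shorter than the time at which I act. Past its clock, the dawn run moves 1.2 percentage points between its last readings, against a scatter of 1 point. It stands at 32.6%, so I read that stall as the ligand's doing, not the starting complex's. Control seems to pass there from time to the ligand budget, so I carry one number from the last dawn reading, with that reading's scatter:

Y = 54.3%

This is the ligand yield, the complex with one exchanged made per incoming ligand charged. On the charge of the asked flask, Y gives 65.2%. The autumn reading of 47.1% is past its clock but still rising, so I expect the flask a little above that reading and below this figure. Grey raises the budget and the other options do not, so I back grey.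

The forecast gives 49.5%, names grey, and puts grey at 66% and blue at 59%, on the ground that “extra incoming ligand attacks the actual limitation”.

The flask gives 48.4%, the best option is grey with a gain of 16 points, grey ends at 64.1% and blue at 53.3%.

    starting complex + incoming ligand ⇌ leaving ligand + complex with one exchanged (K = 0.350, k = 10.0 M⁻¹ h⁻¹)
    complex with one exchanged + incoming ligand ⇌ leaving ligand + complex with two exchanged (K = 0.270, k = 0.470 M⁻¹ h⁻¹)
    leaving ligand + incoming ligand ⇌ idle adduct, settled at all times (K = 50.0 M⁻¹)
    incoming ligand → decomposed reagent (k = 0.320 h⁻¹)
    leaving ligand → by-product carried off (k = 1.90 h⁻¹)

Blue is where forecast and flask part, at 59% against 53.3%. The flask holds 8.73% of its charged ligand at 5.00 h, which at Y is worth 5.7 points, and blue adds 4.9 points. The yield of the flask itself at 5.0 h is 40.3%, lower than the dawn figure. The running short of incoming ligand, here the limiting reagent with 8.73% of its charge free at 5.00 h, may be called the main reason for the flask's 48.4%, since the same run with that running short taken away stands at 76.0%. The neighbour charged with 0.015 M of ligand reckons at Y to 16.3% and stands at 16.3%.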